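**Plan**

1. Locants: ring C is the 1,4-dioxane (O1, C2 carrying the syringyl ring A, C3 carrying CH2OH, O4). Ring B is the benzo ring (C4a on O4, C5 with OMe, C7 with the hydroxypropenyl chain, C8a on O1).
2. Retrosynthesis: remove three silyl ethers; cut the aryl–oxygen bond O1–C8a of ring C to give a threo bromo alcohol with Br on C8a; cut C2–C3 by an aryloxyacetate aldol into an aryloxyacetyl imide and silylated syringaldehyde; cut O4–C3 back to a phenol made from 5-bromovanillin.
3. Forward: Wittig homologation on ring B, the O4–C3 ether, the aldol that joins rings A and B through C2–C3, two reductions and a silylation; ring C is closed last, followed only by desilylation.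
4. Enabling feature: in ring B the C8a–Br bond is ortho to the ether oxygen O4, so the free C2 hydroxyl sits at six-ring distance from C8a through C3–O4–C4a. Palladium inserts into C8a–Br and the alkoxide substitutes at that carbon without any bond to C2 or C3 being broken.
5. Stereochemistry: C2 and C3 are both set in the boron aldol under control of (R)-4-benzyloxazolidin-2-one (syn adduct = threo chain) and are carried with retention into the trans (2S,3S) ring. The E alkene comes from the stabilised ylide.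

Key step: step 9

Remark: the boron enolate of the aryloxyacetyl imide 6 is assumed to show the syn selectivity and facial sense established for alkoxyacetyl imides.

**Route**

Step 1
Reactants: 1 5-bromovanillin (3-bromo-4-hydroxy-5-methoxybenzaldehyde)
Product: 2 ethyl (E)-3-(3-bromo-4-hydroxy-5-methoxyphenyl)prop-2-enoate
Conditions: Ph3P=CHCO2Et (1.3 equiv), toluene, 100 °C
Reagents that add atoms: ethyl (triphenylphosphoranylidene)acetate, CCOC(=O)C=P(c1ccccc1)(c1ccccc1)c1ccccc1
Why: Wittig olefination with an ester-stabilised ylide tolerates the free phenol and should give the E enoate, because oxaphosphetane formation is reversible for such ylides.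

Step 2
Reactants: 3 (R)-4-benzyloxazolidin-2-one
Product: 5 (R)-4-benzyl-3-(bromoacetyl)oxazolidin-2-one, via N-lithio oxazolidinone 4 (not isolated)
Conditions: n-BuLi (1.05 equiv), THF, −78 °C; then BrCH2COBr, −78 to 0 °C
Reagents that add atoms: bromoacetyl bromide, BrCC(Br)=O; n-butyllithium, [Li]CCCC (its lithium stays in 4 only)
Why: N-acylation of a lithiated oxazolidinone by an acid bromide, in which attack at the acyl carbon is much faster than at the CH2Br carbon and the C4 stereocentre of the auxiliary is not involved.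

Step 3
Reactants: 2 ethyl (E)-3-(3-bromo-4-hydroxy-5-methoxyphenyl)prop-2-enoate; 5 (R)-4-benzyl-3-(bromoacetyl)oxazolidin-2-one
Product: 6 (R)-4-benzyl-3-[2-[2-bromo-4-[(E)-3-ethoxy-3-oxoprop-1-enyl]-6-methoxyphenoxy]acetyl]oxazolidin-2-one
Conditions: K2CO3 (1.5 equiv), acetone, 20 to 45 °C
Reagents that add atoms: none
Why: Williamson ether synthesis in which the acidic, doubly ortho-substituted phenoxide displaces bromide from the activated α-bromo imide (SN2), forming the O4–C3 bond (C3 still a CH2 group) under a base too weak to cleave the imide.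

Step 4
Reactants: 7 syringaldehyde (4-hydroxy-3,5-dimethoxybenzaldehyde)
Product: 8 3,5-dimethoxy-4-(triisopropylsilyloxy)benzaldehyde
Conditions: iPr3SiCl (1.2 equiv), imidazole, DMF, 25 °C
Reagents that add atoms: triisopropylsilyl chloride, CC(C)[Si](Cl)(C(C)C)C(C)C
Why: Silylation of the phenol as a bulky triisopropylsilyl ether masks the acidic OH for the boron aldol and the later carbonate-mediated coupling, and it is removable with fluoride at the end.

Step 5
Reactants: 6 (R)-4-benzyl-3-[2-[2-bromo-4-[(E)-3-ethoxy-3-oxoprop-1-enyl]-6-methoxyphenoxy]acetyl]oxazolidin-2-one; 8 3,5-dimethoxy-4-(triisopropylsilyloxy)benzaldehyde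
Product: 11 (R)-4-benzyl-3-[(2R,3S)-2-[2-bromo-4-[(E)-3-ethoxy-3-oxoprop-1-enyl]-6-methoxyphenoxy]-3-[3,5-dimethoxy-4-(triisopropylsilyloxy)phenyl]-3-hydroxypropanoyl]oxazolidin-2-one, via Z-boron enolate 9 (not isolated), via boron aldolate 10 (not isolated)
Conditions: Bu2BOTf (1.2 equiv), iPr2NEt (1.4 equiv), CH2Cl2, −78 to 0 °C; then 8, −78 to 0 °C; then pH 7 NaH2PO4/Na2HPO4 buffer, MeOH, 30% H2O2, 0 °C
Reagents that add atoms: dibutylboron triflate, CCCCB(CCCC)OS(=O)(=O)C(F)(F)F (its Bu2B group stays in 9 and 10 only)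
Why: Evans syn-aldol reaction in which the Z-boron enolate reacts through a closed Zimmerman–Traxler chair on the face away from the benzyl group of the (R)-auxiliary, which should set the acyl C2 as R and the carbinol C3 as S (the later ring carbons C3 and C2) in the syn, that is threo, relationship.

Step 6
Reactants: 11 the syn-aldol adduct named in step 5
Product: 12 ethyl (E)-3-[3-bromo-4-[(1S,2S)-1-[3,5-dimethoxy-4-(triisopropylsilyloxy)phenyl]-1,3-dihydroxypropan-2-yl]oxy-5-methoxyphenyl]prop-2-enoate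
Conditions: NaBH4, THF/H2O (4:1), 0 to 20 °C
Reagents that add atoms: none
Why: Reductive cleavage of an N-acyloxazolidinone by NaBH4 in wet THF takes place at the activated exocyclic imide carbonyl, should leave the conjugated ethyl ester untouched, releases the auxiliary and breaks no bond to either stereocentre.

Step 7
Reactants: 12 the diol ester named in step 6
Product: 13 (1S,2S)-2-[2-bromo-4-[(E)-3-hydroxyprop-1-enyl]-6-methoxyphenoxy]-1-[3,5-dimethoxy-4-(triisopropylsilyloxy)phenyl]propane-1,3-diol
Conditions: iBu2AlH (6 equiv), CH2Cl2, −78 to 0 °C; aqueous potassium sodium tartrate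
Reagents that add atoms: none
Why: 1,2-Reduction of an α,β-unsaturated ester by diisobutylaluminium hydride should give the E allylic alcohol without touching the aryl bromide, the alkene or the aryl silyl ether.

Step 8
Reactants: 13 the triol named in step 7
Product: 14 (1S,2S)-2-[2-bromo-6-methoxy-4-[(E)-3-(triisopropylsilyloxy)prop-1-enyl]phenoxy]-1-[3,5-dimethoxy-4-(triisopropylsilyloxy)phenyl]-3-(triisopropylsilyloxy)propan-1-ol
Conditions: iPr3SiCl (2.3 equiv), imidazole, DMF, 0 to 20 °C
Reagents that add atoms: triisopropylsilyl chloride, CC(C)[Si](Cl)(C(C)C)C(C)C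
Why: Sterically controlled silylation in which the bulky chlorosilane should react with the two primary hydroxyls and leave the hindered secondary benzylic hydroxyl as the only free nucleophile for ring closure, with a silyl group that does not migrate under carbonate.

Step 9
Reactants: 14 the bromo alcohol named in step 8
Product: 15 (2S,3S)-2-[3,5-dimethoxy-4-(triisopropylsilyloxy)phenyl]-5-methoxy-3-[(triisopropylsilyloxy)methyl]-7-[(E)-3-(triisopropylsilyloxy)prop-1-enyl]-2,3-dihydro-1,4-benzodioxine
Conditions: Pd(OAc)2 (5 mol %), racemic 2-(di-tert-butylphosphino)-1,1'-binaphthyl (6 mol %), Cs2CO3 (1.5 equiv), degassed toluene, 70 °C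
Reagents that add atoms: none
Why: Zerovalent palladium carrying one bulky phosphine (formed in the flask from Pd(OAc)2) inserts into the C8a–Br bond of ring B, carbonate exchanges bromide for the C2 alkoxide to give a seven-membered aryl(alkoxo) chelate of divalent palladium, and C–O reductive elimination forms O1–C8a and returns the catalyst. The closest known reaction type is the palladium-catalysed intramolecular etherification of 2-(2-bromoaryloxy)ethanols to 1,4-benzodioxanes (Buchwald–Hartwig C–O coupling), which accepts secondary alcohols and leaves carbinol stereocentres intact. Ring C closes in the 6-exo mode by ipso substitution at C8a, the departing bromide lying outside the new ring. No stereocentre is created: no bond to C2 or C3 is broken, so the (S,S) threo chain from step 5 should become the trans-diequatorial (2S,3S) ring. The step needs reductive elimination to outrun β-hydride elimination of the benzylic alkoxide, which the di-tert-butylbiaryl phosphine and the chelate favour, and it needs a single oxygen and a single carbon to react, which is secured because the C2 hydroxyl is the only free OH and C8a, ortho to O4, carries the only halogen.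

Step 10
Reactants: 15 the tris(triisopropylsilyl) ether named in step 9
Product: 16 4-[(2S,3S)-3-(hydroxymethyl)-7-[(E)-3-hydroxyprop-1-enyl]-5-methoxy-2,3-dihydro-1,4-benzodioxin-2-yl]-2,6-dimethoxyphenol
Conditions: Bu4NF (4 equiv), AcOH (4 equiv), THF, 0 to 20 °C
Reagents that add atoms: none
Why: Fluoride-mediated cleavage of the three Si–O bonds, buffered with acetic acid so that the liberated syringyl phenoxide does not open ring C through a quinone methide, should release the target without touching the stereocentres or the alkene.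

**Compound list**

1 | 5-bromovanillin (3-bromo-4-hydroxy-5-methoxybenzaldehyde) | COc1cc(C=O)cc(Br)c1O | starting material
2 | ethyl (E)-3-(3-bromo-4-hydroxy-5-methoxyphenyl)prop-2-enoate | CCOC(=O)/C=C/c1cc(Br)c(O)c(OC)c1 | intermediate
3 | (R)-4-benzyloxazolidin-2-one | O=C1N[C@H](Cc2ccccc2)CO1 | starting material
4 | N-lithio-(R)-4-benzyloxazolidin-2-one (not isolated) | [Li]N1[C@H](Cc2ccccc2)COC1=O | intermediate
5 | (R)-4-benzyl-3-(bromoacetyl)oxazolidin-2-one | O=C(CBr)N1[C@H](Cc2ccccc2)COC1=O | intermediate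
6 | (R)-4-benzyl-3-[2-[2-bromo-4-[(E)-3-ethoxy-3-oxoprop-1-enyl]-6-methoxyphenoxy]acetyl]oxazolidin-2-one | O=C(COc1c(Br)cc(/C=C/C(=O)OCC)cc1OC)N1[C@H](Cc2ccccc2)COC1=O | intermediate
7 | syringaldehyde (4-hydroxy-3,5-dimethoxybenzaldehyde) | COc1cc(C=O)cc(OC)c1O | starting material
8 | 3,5-dimethoxy-4-(triisopropylsilyloxy)benzaldehyde | COc1cc(C=O)cc(OC)c1O[Si](C(C)C)(C(C)C)C(C)C | intermediate
9 | Z-dibutylboron enolate of 6 (B–O and aryl–O cis; not isolated) | CCCCB(CCCC)O/C(=C\Oc1c(Br)cc(/C=C/C(=O)OCC)cc1OC)N1[C@H](Cc2ccccc2)COC1=O | intermediate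
10 | O-dibutylboryl derivative of aldol adduct 11 (2R,3S; not isolated) | O=C(N1[C@H](Cc2ccccc2)COC1=O)[C@H](Oc1c(Br)cc(/C=C/C(=O)OCC)cc1OC)[C@@H](OB(CCCC)CCCC)c1cc(OC)c(O[Si](C(C)C)(C(C)C)C(C)C)c(OC)c1 | intermediate
11 | (R)-4-benzyl-3-[(2R,3S)-2-[2-bromo-4-[(E)-3-ethoxy-3-oxoprop-1-enyl]-6-methoxyphenoxy]-3-[3,5-dimethoxy-4-(triisopropylsilyloxy)phenyl]-3-hydroxypropanoyl]oxazolidin-2-one | O=C(N1[C@H](Cc2ccccc2)COC1=O)[C@H](Oc1c(Br)cc(/C=C/C(=O)OCC)cc1OC)[C@@H](O)c1cc(OC)c(O[Si](C(C)C)(C(C)C)C(C)C)c(OC)c1 | intermediate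
12 | ethyl (E)-3-[3-bromo-4-[(1S,2S)-1-[3,5-dimethoxy-4-(triisopropylsilyloxy)phenyl]-1,3-dihydroxypropan-2-yl]oxy-5-methoxyphenyl]prop-2-enoate | COc1cc([C@H](O)[C@H](CO)Oc2c(Br)cc(/C=C/C(=O)OCC)cc2OC)cc(OC)c1O[Si](C(C)C)(C(C)C)C(C)C | intermediate
13 | (1S,2S)-2-[2-bromo-4-[(E)-3-hydroxyprop-1-enyl]-6-methoxyphenoxy]-1-[3,5-dimethoxy-4-(triisopropylsilyloxy)phenyl]propane-1,3-diol | COc1cc([C@H](O)[C@H](CO)Oc2c(Br)cc(/C=C/CO)cc2OC)cc(OC)c1O[Si](C(C)C)(C(C)C)C(C)C | intermediate
14 | (1S,2S)-2-[2-bromo-6-methoxy-4-[(E)-3-(triisopropylsilyloxy)prop-1-enyl]phenoxy]-1-[3,5-dimethoxy-4-(triisopropylsilyloxy)phenyl]-3-(triisopropylsilyloxy)propan-1-ol | COc1cc([C@H](O)[C@H](CO[Si](C(C)C)(C(C)C)C(C)C)Oc2c(Br)cc(/C=C/CO[Si](C(C)C)(C(C)C)C(C)C)cc2OC)cc(OC)c1O[Si](C(C)C)(C(C)C)C(C)C | intermediate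
15 | (2S,3S)-2-[3,5-dimethoxy-4-(triisopropylsilyloxy)phenyl]-5-methoxy-3-[(triisopropylsilyloxy)methyl]-7-[(E)-3-(triisopropylsilyloxy)prop-1-enyl]-2,3-dihydro-1,4-benzodioxine | COc1cc([C@@H]2Oc3cc(/C=C/CO[Si](C(C)C)(C(C)C)C(C)C)cc(OC)c3O[C@H]2CO[Si](C(C)C)(C(C)C)C(C)C)cc(OC)c1O[Si](C(C)C)(C(C)C)C(C)C | intermediate
16 | 4-[(2S,3S)-3-(hydroxymethyl)-7-[(E)-3-hydroxyprop-1-enyl]-5-methoxy-2,3-dihydro-1,4-benzodioxin-2-yl]-2,6-dimethoxyphenol | COc1cc([C@@H]2Oc3cc(/C=C/CO)cc(OC)c3O[C@H]2CO)cc(OC)c1O | target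

**Summary**

Total step count: 10.
Longest linear sequence: 8 steps (steps 1, 3, 5, 6, 7, 8, 9 and 10, from 5-bromovanillin).

**Steps most likely to fail**

1. Step 9. β-Hydride elimination from the palladium benzylic alkoxide may outrun C–O reductive elimination, which would oxidise the C2 carbinol to the ketone and replace the bromine by hydrogen. The fallback closes ring C at the other end of O1 (O1–C2 instead of O1–C8a) and sets out from 14. Miyaura borylation (bis(pinacolato)diboron, PdCl2[1,1'-bis(diphenylphosphino)ferrocene], KOAc, dioxane, 80 °C) should give the aryl pinacol boronate F1. Oxidation with NaBO3·4H2O in THF/H2O should give the catechol monoether phenol F2. A sulfonic acid resin (Amberlyst 15) in CH2Cl2 at 0 °C should then ionise the 4-silyloxybenzylic alcohol, and the C8a phenol should trap the cation from the face anti to the C3 substituent. C3 is untouched, and C2 is re-formed to the more stable trans ring. The fallback comes back to the route at 15.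

2. Step 5. Facial or syn/anti selectivity may be eroded, or the adduct may undergo retro-aldol cleavage, with the electron-rich hindered aldehyde and the bulky aryloxy enolate. The fallback sets both centres by catalytic reduction instead of C–C bond formation and sets out from 8 and 2. Roskamp homologation of 8 (ethyl diazoacetate, SnCl2, CH2Cl2) should give the β-keto ester F3. Bromination with N-bromosuccinimide and catalytic NH4OAc in Et2O should give the α-bromo β-keto ester F4. Displacement of bromide by phenol 2 (K2CO3, acetone) should give the α-aryloxy β-keto ester F5, whose α-centre epimerises freely. Asymmetric transfer hydrogenation with dynamic kinetic resolution (RuCl(p-cymene)[(R,R)-N-tosyl-1,2-diphenylethylenediamine], HCO2H/Et3N, CH2Cl2, 30 °C) is expected, by analogy with α-alkoxy β-keto esters, to give the syn hydroxy diester F6. The ligand enantiomer is chosen for the 3S carbinol, which the usual aryl ketone model assigns to the R,R ligand. Reduction of both ester groups with iBu2AlH (CH2Cl2, −78 to 0 °C) comes back to the route at 13.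

3. Step 3. The phenoxide may attack the exocyclic imide carbonyl (acyl transfer with loss of the auxiliary) instead of the CH2Br carbon, or carbonate may cleave the imide. The fallback makes the ether bond first and the imide bond second and sets out from 2. Alkylation with tert-butyl bromoacetate (K2CO3, acetone) should give the tert-butyl aryloxyacetate F7. CF3CO2H in CH2Cl2 should give the aryloxyacetic acid F8 with the ethyl enoate intact. Pivaloyl chloride and Et3N in THF at −20 °C should give the pivalic mixed anhydride F9, which is acylated in the same flask by oxazolidinone 3 with LiCl. The fallback comes back to the route at 6, and step 2 is then not needed.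

**Further compounds**

F1 | step 9 | (1S,2S)-1-[3,5-dimethoxy-4-(triisopropylsilyloxy)phenyl]-2-[2-methoxy-6-(4,4,5,5-tetramethyl-1,3,2-dioxaborolan-2-yl)-4-[(E)-3-(triisopropylsilyloxy)prop-1-enyl]phenoxy]-3-(triisopropylsilyloxy)propan-1-ol | COc1cc([C@H](O)[C@H](CO[Si](C(C)C)(C(C)C)C(C)C)Oc2c(B3OC(C)(C)C(C)(C)O3)cc(/C=C/CO[Si](C(C)C)(C(C)C)C(C)C)cc2OC)cc(OC)c1O[Si](C(C)C)(C(C)C)C(C)C
F2 | step 9 | (1S,2S)-1-[3,5-dimethoxy-4-(triisopropylsilyloxy)phenyl]-2-[2-hydroxy-6-methoxy-4-[(E)-3-(triisopropylsilyloxy)prop-1-enyl]phenoxy]-3-(triisopropylsilyloxy)propan-1-ol | COc1cc([C@H](O)[C@H](CO[Si](C(C)C)(C(C)C)C(C)C)Oc2c(O)cc(/C=C/CO[Si](C(C)C)(C(C)C)C(C)C)cc2OC)cc(OC)c1O[Si](C(C)C)(C(C)C)C(C)C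
F3 | step 5 | ethyl 3-[3,5-dimethoxy-4-(triisopropylsilyloxy)phenyl]-3-oxopropanoate | CCOC(=O)CC(=O)c1cc(OC)c(O[Si](C(C)C)(C(C)C)C(C)C)c(OC)c1
F4 | step 5 | ethyl 2-bromo-3-[3,5-dimethoxy-4-(triisopropylsilyloxy)phenyl]-3-oxopropanoate (racemic) | CCOC(=O)C(Br)C(=O)c1cc(OC)c(O[Si](C(C)C)(C(C)C)C(C)C)c(OC)c1
F5 | step 5 | ethyl 2-[2-bromo-4-[(E)-3-ethoxy-3-oxoprop-1-enyl]-6-methoxyphenoxy]-3-[3,5-dimethoxy-4-(triisopropylsilyloxy)phenyl]-3-oxopropanoate (racemic, α-centre labile) | CCOC(=O)/C=C/c1cc(Br)c(OC(C(=O)OCC)C(=O)c2cc(OC)c(O[Si](C(C)C)(C(C)C)C(C)C)c(OC)c2)c(OC)c1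
F6 | step 5 | ethyl (2R,3S)-2-[2-bromo-4-[(E)-3-ethoxy-3-oxoprop-1-enyl]-6-methoxyphenoxy]-3-[3,5-dimethoxy-4-(triisopropylsilyloxy)phenyl]-3-hydroxypropanoate | CCOC(=O)[C@H](Oc1c(Br)cc(/C=C/C(=O)OCC)cc1OC)[C@@H](O)c1cc(OC)c(O[Si](C(C)C)(C(C)C)C(C)C)c(OC)c1
F7 | step 3 | tert-butyl 2-[2-bromo-4-[(E)-3-ethoxy-3-oxoprop-1-enyl]-6-methoxyphenoxy]acetate | CC(C)(C)OC(=O)COc1c(Br)cc(/C=C/C(=O)OCC)cc1OC
F8 | step 3 | 2-[2-bromo-4-[(E)-3-ethoxy-3-oxoprop-1-enyl]-6-methoxyphenoxy]acetic acid | OC(=O)COc1c(Br)cc(/C=C/C(=O)OCC)cc1OC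
F9 | step 3 | mixed anhydride of F8 and pivalic acid (not isolated) | CC(C)(C)C(=O)OC(=O)COc1c(Br)cc(/C=C/C(=O)OCC)cc1OC
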